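in all of them: added ligand 70 µM

|  | starting material | enzyme | remark | time |
|---|---|---|---|---|
| green | 0.10 M (fed, over 4.0 h) | 13 µM | run made earlier |  |
| violet | 0.10 M (fed, over 4.0 h) | 30 µM | run made earlier |  |
| ochre | 0.15 M (fed, over 4.0 h) | 20 µM | run made earlier |  |
| flask | 0.10 M (fed, over 4.0 h) | 20 µM |  | 4.0 h |

| run | time / h | target / % | starting material / % |
|---|---|---|---|
| green | 0.333 | 2.0 | 8.3 |
| green | 0.667 | 2.9 | 16.4 |
| green | 1.50 | 2.7 | 30.6 |
| green | 4.00 | 25.1 | 74.5 |
| violet | 0.333 | 2.0 | 7.6 |
| violet | 0.667 | 4.9 | 12.1 |
| violet | 1.50 | 13.0 | 21.9 |
| violet | 4.00 | 60.4 | 41.3 |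
| ochre | 1.00 | 4.8 | 21.3 |
| ochre | 2.00 | 12.7 | 36.8 |
| ochre | 3.00 | 24.1 | 52.6 |
| ochre | 4.00 | 34.5 | 66.2 |

(standard deviation of a reading: 1 percentage point)

- what may be going on: enzyme + added ligand <-> idle complex; starting material + enzyme -> target + enzyme
- percentages count the whole charge, also what has not yet gone in

- how much target the flask holds at 4.0 h, in percent of the starting material charged
- how much starting material the flask holds at 4.0 h, in percent of the starting material charged

**The feed.** The easy step comes first: a steady feed has delivered 8.32 % of the charge by 0.333 h, and the violet run then holds 7.6 % starting material and 2.0 % target. We follow one molecule. Once in, it waits for free enzyme, while the added ligand, charged above the enzyme in every run, keeps part of the enzyme as idle complex, the off-cycle form. We assume this binding is quick.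

**The middle.** At 1.50 h the green and violet runs have parted: green reads 2.7 % target and violet 13.0 %, a gap wider than the gap in enzyme.

**The end.** At 4.00 h the feed stops, and green sums to 99.6 % and violet to 102 %. So we take each molecule as standing at a fork, turned or waiting, and describe a run by the end odds, target over starting material. Green reads 0.337 and violet 1.46.

If the ligand holds most of the enzyme, free enzyme follows the loading, the enzyme charge over the ligand left after binding it. That is 0.228 for green, 0.750 for violet and 0.400 for the flask. Between the two runs the odds rise as the loading to the power 1.23. This steepness, the logarithm of the odds ratio over that of the loading ratio, is a reading.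

**Our reckoning.** For the flask it gives odds of 0.674, so 40.3 % target and 59.7 % starting material.

**The forecast.** It says 39 % target and 61 % starting material, its target 1.2 percentage points below ours, and of the enzyme runs it says: “That fits tight binding by excess ligand”.

**The flask.** It gives 40.6 % target and 59.4 % starting material.

    enzyme + added ligand ⇌ idle complex, settled at all times (K = 69000 M⁻¹)
    starting material + enzyme → target + enzyme, rate k2*[starting material]*[enzyme]/(1 + ([starting material]/Km2)) (39.0 mM, k = 2400 M⁻¹ min⁻¹)

**Idle enzyme.** At 4.00 h the flask has 78.9 % of its catalyst as idle complex against 21.1 % as enzyme, and its odds of 0.684 put the steepness from green at 1.26. Carried to the neighbour charged with 2.8 × 10⁻⁴ M added ligand, our steepness gives odds of 0.0882, or 8.11 % target, where that neighbour at 4.00 h, with 5.26 % of its catalyst as enzyme, holds 11.5 % target.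

The earlier runs and the new flask were computed from invented constants; noise was put on by code.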